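The target is what we read in every flask, so whatever we say about the two reactants has to be reckoned back from it.

| flask | starting material | coupling partner | time |
|---|---|---|---|
| theta | 300 mM | 450 mM |  |
| gamma | 150 mM | 300 mM |  |
| zeta | 300 mM | 230 mM |  |
| beta | 600 mM | 450 mM |  |
| alpha | 300 mM | 98.0 mM | 25 min |

| theta run: time / min | theta run: [target] / mM | gamma run: time / min | gamma run: [target] / mM | zeta run: time / min | zeta run: [target] / mM | beta run: time / min | beta run: [target] / mM |
|---|---|---|---|---|---|---|---|
| 1.0 | 9.3 | 1.0 | 1.8 | 1.0 | 7.4 | 1.0 | 16.6 |
| 1.7 | 17.6 | 1.7 | 7.7 | 1.7 | 13.7 | 1.7 | 21.7 |
| 2.9 | 26.0 | 2.9 | 12.3 | 2.9 | 12.6 | 2.9 | 40.9 |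
| 5.0 | 41.9 | 5.0 | 16.8 | 5.0 | 21.6 | 5.0 | 62.9 |
| 8.5 | 63.3 | 8.5 | 29.3 | 8.5 | 31.4 | 8.5 | 90.5 |
| 15 | 77.7 | 15 | 41.7 | 15 | 52.4 | 15 | 115.2 |
| 25 | 88.4 | 25 | 52.2 | 25 | 64.1 | 25 | 130.6 |

(standard deviation of a reading: 2 mM)

- Overall: starting material + coupling partner -> target.
- Constant volume, constant temperature.
- A reading of a species includes what of it is bound.
- "The second partner" is coupling partner.
- An order is taken over about fifteen percent of the charge, up and down.

- the exponent of [starting material] in the starting rate at the charge of the theta run (at the point where two percent of the starting material have become target) (one fixed amount of target, the same in the runs compared)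
- the exponent of [coupling partner] in the starting rate at the charge of the theta run (at the point where two percent of the starting material have become target)
- target in the alpha run at 25 min, as a share of the starting material charged

The beta run doubles the starting material of the theta run, yet at 5.0 min its target stands 1.50 times as high as in theta, so the rate does not follow the starting material in proportion, and we stay at 300 mM, the charge that the zeta and alpha runs share. In the alpha run the coupling partner is the limiting reagent, 98.0 mM against 300 mM, so we work with what is left of it: if it goes pseudo-first-order at one charge of starting material, the same fraction stands after the same time, whatever its own charge. The zeta run gives the fraction left φ = 0.721, the share of the coupling partner charged that is not found as target at 25 min. But the theta run reads 0.804 at the same time, so φ shifts with the charge, and we take it from zeta, the nearer flask. Our own reckoning for the alpha run is then 27.3 mM of target, or 9.10% of its starting material.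

The forecast gives exponents of 0.65 in starting material and 0.95 in coupling partner, and for the alpha run 11%, a figure above ours that comes from its own rate law with a ceiling, on the ground that “All runs then stall far before reactants run out”.

The flask gives exponents of 0.58 and 1.2, and 11.2% in the alpha run.

    starting material + coupling partner → target (0.3684 M⁻¹ min⁻¹)
    starting material + 2 coupling partner → target + coupling partner (0.2076 M⁻² min⁻¹)
    2 starting material ⇌ idle substrate dimer, settled at all times (39.70 M⁻¹)
    target + coupling partner → side product (0.1428 M⁻¹ min⁻¹)

So the number to watch in the alpha run is its fraction left, 0.657, lower than the 0.721 read in zeta and still high for a flask with the starting material in excess. It stands that high because of the joining of starting material to idle substrate dimer: with that joining taken away, the alpha run reaches 26.3% of target, and its fraction left drops to 0.195.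

All runs were computed for an exercise.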